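**Retrosynthetic overview**
1. Target 28 ← oxidation of the C14 alcohol and removal of a C9/C14 silylene ← lactone 26, which already holds both rings and all stereocentres.
2. Key disconnection C5–C6: 26 ← acyclic (Z)-alkenyl iodide/C6 aldehyde 23 by a Nozaki–Hiyama–Kishi closure; the ten-membered carbocycle forms first, then the C6 alkoxide closes the five-membered lactone onto C12 in the same operation.
3. Enabling feature: C6 is both the allylic carbinol carbon beside the cis C4=C5 bond and the γ-carbon of the O–C12(=O)–C11(=C13)–C7 lactone ring, so a C5 alkenyl-metal adding to a C6 aldehyde leaves an alkoxide 1,4 to the C12 ester; the two cis alkenes (C4=C5, C1=C10) of the ten-membered ring let the chain fold.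
4. 23 ← C7–C8 bond by indium Barbier allylation of α-hydroxy lactol 13 with bromide 17 (C7 and C8 set from C9), then silylene, ester and acetal adjustments.
5. 13 ← dimethyl (S)-malate (supplies C9) + aldehyde 6 by a Stobbe-type condensation (C1=C10); 6 ← carbocupration of propyne (Z-C4=C5).

Key step: step 12

Remark: C-locants are the germacranolide locants of the target (C5 alkene CH, C6 lactone carbinol, C12 lactone carbonyl, C14 formyl carbon) and are kept for all intermediates; Grignard solution 1 and anhydride 21 are taken as purchased.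

**Route**

Step 1
Reactants: 1 2-(1,3-dioxolan-2-yl)ethylmagnesium bromide (THF solution); 2 propyne
Product: 5 2-[(3Z)-4-iodo-3-methylbut-3-en-1-yl]-1,3-dioxolane, via alkylcopper 3 (not isolated), via alkenylcopper 4 (not isolated)
Conditions: CuBr·SMe2 (1 equiv), Et2O/Me2S/THF, −45 °C; propyne, −25 °C; I2, THF, −50 → 0 °C
Reagents that add atoms: iodine, II
Why: Normant carbocupration adds the alkylcopper syn across propyne with the alkyl group on the methyl-bearing carbon, so iodinolysis with retention should give the alkenyl iodide with iodine cis to the chain (Z), the geometry needed at C4=C5.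

Step 2
Reactants: 5 2-[(3Z)-4-iodo-3-methylbut-3-en-1-yl]-1,3-dioxolane
Product: 6 (4Z)-5-iodo-4-methylpent-4-enal
Conditions: 1 M HCl, THF, rt
Reagents that add atoms: water, O
Why: Acid-catalysed acetal hydrolysis should unmask the C1 aldehyde without touching the trisubstituted alkenyl iodide, and no stereocentre is involved.

Step 3
Reactants: 6 (4Z)-5-iodo-4-methylpent-4-enal; 7 dimethyl (2S)-2-hydroxybutanedioate (dimethyl L-malate)
Product: 10 (2S,3E,7Z)-2-hydroxy-8-iodo-3-(methoxycarbonyl)-7-methylocta-3,7-dienoic acid, via dilithium alkoxide-enolate 8 (not isolated), via paraconate lactone 9 (not isolated)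
Conditions: LiN(SiMe3)2 (2.2 equiv), THF, −78 → −20 °C; 6, −78 → 0 °C; KOtBu (1.2 equiv), 0 °C → rt; 1 M HCl
Reagents that add atoms: none
Why: The Fráter–Seebach alkoxide-enolate of malate should add to the aldehyde (aldol), the new alkoxide lactonises onto the ester beside the carbinol, and base-induced E1cB opening of this paraconate (Stobbe condensation) should give the thermodynamically preferred E-alkylidene half-ester with the chain trans to CO2Me, erasing the two transient centres while the malate carbinol centre (future C9) stays an untouched alkoxide.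

Step 4
Reactants: 10 (2S,3E,7Z)-2-hydroxy-8-iodo-3-(methoxycarbonyl)-7-methylocta-3,7-dienoic acid
Product: 12 (3S,4Z)-3-hydroxy-4-[(4Z)-5-iodo-4-methylpent-4-en-1-ylidene]oxolan-2-one, via dihydroxy acid 11 (not isolated)
Conditions: iBu2AlH (5 equiv), CH2Cl2/THF, −78 → −30 °C; 1 M HCl, rt
Reagents that add atoms: none
Why: iBu2AlH should reduce the conjugated methyl ester by 1,2-addition while the carboxylate and alkoxide are only deprotonated, and acidification lets the γ-hydroxy acid close to the γ-lactone, which differentiates C8 (lactone carbonyl) from C14 (ring CH2–O) with no new stereocentre.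

Step 5
Reactants: 12 (3S,4Z)-3-hydroxy-4-[(4Z)-5-iodo-4-methylpent-4-en-1-ylidene]oxolan-2-one
Product: 13 (3S,4Z)-4-[(4Z)-5-iodo-4-methylpent-4-en-1-ylidene]oxolane-2,3-diol (anomer mixture)
Conditions: iBu2AlH (2.2 equiv), CH2Cl2, −78 °C; aq. KNaC4H4O6 (tartrate)
Reagents that add atoms: none
Why: Partial reduction of a γ-lactone with iBu2AlH at −78 °C should stop at the aluminium hemiacetal and give the lactol, a masked α-hydroxy aldehyde at C8 whose anomeric centre is of no consequence.

Step 6
Reactants: 14 methyl acrylate; 15 2,2-dimethoxyacetaldehyde (60% in water)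
Product: 16 methyl 3-hydroxy-4,4-dimethoxy-2-methylidenebutanoate (racemic)
Conditions: DABCO (0.5 equiv), 1,4-dioxane/H2O, rt
Reagents that add atoms: none
Why: The Morita–Baylis–Hillman reaction of an activated α-alkoxy aldehyde with methyl acrylate should give the allylic alcohol, whose racemic carbinol centre is removed in the next step.

Step 7
Reactants: 16 methyl 3-hydroxy-4,4-dimethoxy-2-methylidenebutanoate
Product: 17 methyl (2Z)-2-(bromomethyl)-4,4-dimethoxybut-2-enoate
Conditions: NBS, Me2S, CH2Cl2, 0 °C → rt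
Reagents that add atoms: N-bromosuccinimide, O=C1CCC(=O)N1Br
Why: The alkoxysulfonium salt formed with the NBS–Me2S reagent should be displaced by bromide with allylic transposition (SN2'), giving the conjugated bromomethyl enoate with the acetal carbon trans to the ester.

Step 8
Reactants: 13 (3S,4Z)-4-[(4Z)-5-iodo-4-methylpent-4-en-1-ylidene]oxolane-2,3-diol; 17 methyl (2Z)-2-(bromomethyl)-4,4-dimethoxybut-2-enoate
Product: 19 methyl (3R,4S,5S,6Z,10Z)-3-(dimethoxymethyl)-4,5-dihydroxy-6-(hydroxymethyl)-11-iodo-10-methyl-2-methylideneundeca-6,10-dienoate, via allylindium reagent 18 (not isolated)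
Conditions: indium powder (2 equiv), 17 (2 equiv), THF/H2O (1:1), rt
Reagents that add atoms: none
Why: In this aqueous Barbier allylation the allylindium should react at its γ-carbon with the open α-hydroxy aldehyde form of the lactol through a chair-like transition state that gives the syn C7/C8 relationship whatever the bromide geometry, while chelation of indium by the free C9 hydroxyl should direct attack to the face that gives the syn (threo) C8/C9 diol, so C7 and C8 are set from C9.

Step 9
Reactants: 19 methyl (3R,4S,5S,6Z,10Z)-3-(dimethoxymethyl)-4,5-dihydroxy-6-(hydroxymethyl)-11-iodo-10-methyl-2-methylideneundeca-6,10-dienoate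
Product: 20 methyl (3R,4S)-4-[(4S,5Z)-2,2-di-tert-butyl-5-[(4Z)-5-iodo-4-methylpent-4-en-1-ylidene]-1,3,2-dioxasilinan-4-yl]-3-(dimethoxymethyl)-4-hydroxy-2-methylidenebutanoate
Conditions: tBu2Si(OTf)2 (1.05 equiv), pyridine, DMF, −40 → 0 °C
Reagents that add atoms: di-tert-butylsilyl bis(trifluoromethanesulfonate), CC(C)(C)[Si](OS(=O)(=O)C(F)(F)F)(OS(=O)(=O)C(F)(F)F)C(C)(C)C
Why: The silylene bis(triflate) should bridge the 1,3-diol (primary C14–OH and C9–OH) as a six-membered dioxasilinane in preference to the five- or seven-membered alternatives, leaving only the C8 hydroxyl free.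

Step 10
Reactants: 20 silylene-protected hydroxy ester; 21 (2S)-2-methylbutanoic anhydride
Product: 22 methyl (3R,4S)-4-[(4S,5Z)-2,2-di-tert-butyl-5-[(4Z)-5-iodo-4-methylpent-4-en-1-ylidene]-1,3,2-dioxasilinan-4-yl]-3-(dimethoxymethyl)-2-methylidene-4-[(2S)-2-methylbutanoyloxy]butanoate
Conditions: DMAP (0.2 equiv), pyridine, CH2Cl2, rt
Reagents that add atoms: none
Why: DMAP-catalysed acylation of the one remaining secondary hydroxyl (C8) by the anhydride should install the (S)-2-methylbutanoate without disturbing its α-centre.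

Step 11
Reactants: 22 dimethyl acetal ester
Product: 23 methyl (3R,4S)-4-[(4S,5Z)-2,2-di-tert-butyl-5-[(4Z)-5-iodo-4-methylpent-4-en-1-ylidene]-1,3,2-dioxasilinan-4-yl]-3-formyl-2-methylidene-4-[(2S)-2-methylbutanoyloxy]butanoate
Conditions: TFA/H2O (9:1), CH2Cl2, 0 °C; aq. NaH2PO4/Na2HPO4 (pH 7); used crude
Reagents that add atoms: water, O
Why: Aqueous acid should hydrolyse the dimethyl acetal to the C6 aldehyde under non-basic conditions that avoid β-elimination of the C8 ester and enolisation at C7.

Step 12
Reactants: 23 (Z)-alkenyl iodide C6 aldehyde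
Product: 26 (6R,7S,8S,9S)-9,14-O-(di-tert-butylsilanediyl)-9,14-dihydroxy-8-[(2S)-2-methylbutanoyloxy]germacra-1(10)Z,4Z,11(13)-trien-12,6-olide, via alkenylchromium dichloride 24 (not isolated), via seco hydroxy ester 25 (not isolated)
Conditions: CrCl2 (15 equiv), NiCl2 (0.2 equiv), DMSO/THF (3:1), slow addition to 0.002 M, rt; aq. NH4Cl; PPTS (cat.), CH2Cl2, rt
Reagents that add atoms: none
Why: Zerovalent nickel, formed from NiCl2 by CrCl2, inserts into the C5–I bond of 23, the alkenyl group passes to trivalent chromium (24) and adds to the C6 aldehyde, and the chromium alkoxide 25 then attacks the C12 methyl ester and expels methoxide (completed by PPTS), so one operation should make the C5–C6 bond, the ten-membered ring, the C6 stereocentre and the α-methylene-γ-lactone. The closest known reaction type is the Nozaki–Hiyama–Kishi macrocyclisation of iodoalkenyl aldehydes to nine- and ten-membered rings, coupled with the alkoxide-to-ester lactonisation familiar from chromium-mediated 2-(alkoxycarbonyl)allylations. The carbocycle closes in a 10-exo-trig mode (C5 onto the C6 carbonyl) and the lactone in a 5-exo-trig mode (O6 onto C12). C6 is controlled by the adjacent C7 centre: in the Felkin–Anh arrangement the C8 branch, which is part of the forming ring, stands anti to the incoming C5 and the acrylate arm takes the medium position, which should give the 6R carbinol with O6 trans to the C7–C11 bond and hence the trans-fused lactone. The step needs retention of the Z geometry at C4=C5 (alkenylchromium reagents are configurationally stable), attack at the aldehyde only (organochromium reagents leave the two esters and the acrylate alone) and ring closure faster than oligomerisation, which slow addition to 0.002 M, the two cis double bonds and the dioxasilinane ring (it holds O9 and C14 as in the hydrogen-bonded hydroxy-enal of the target) are meant to secure.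

Step 13
Reactants: 26 silylene-protected lactone
Product: 27 (6R,7S,8S,9S)-9,14-dihydroxy-8-[(2S)-2-methylbutanoyloxy]germacra-1(10)Z,4Z,11(13)-trien-12,6-olide
Conditions: HF·pyridine, pyridine, THF, 0 °C → rt
Reagents that add atoms: none
Why: Fluoride should cleave the two Si–O bonds of the silylene selectively, leaving the lactone, the ester and the alkenes intact.

Step 14
Reactants: 27 C9/C14 diol
Product: 28 (6R,7S,8S,9S)-9-hydroxy-8-[(2S)-2-methylbutanoyloxy]-14-oxogermacra-1(10)E,4Z,11(13)-trien-12,6-olide (target)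
Conditions: TEMPO (0.1 equiv), PhI(OAc)2 (1.1 equiv), CH2Cl2, rt
Reagents that add atoms: none
Why: The oxoammonium cycle of TEMPO with PhI(OAc)2 should oxidise the primary allylic C14 alcohol much faster than the secondary C9 alcohol and stop at the aldehyde, giving the enal of the target with unchanged alkene geometry.

**Compound list**
1 | 2-(1,3-dioxolan-2-yl)ethylmagnesium bromide | Br[Mg]CCC1OCCO1 | starting material
2 | propyne | CC#C | starting material
3 | 2-(1,3-dioxolan-2-yl)ethylcopper (MgBr2 complex) | [Cu]CCC1OCCO1 | intermediate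
4 | (1Z)-4-(1,3-dioxolan-2-yl)-2-methylbut-1-enylcopper | [Cu]/C=C(/C)CCC1OCCO1 | intermediate
5 | 2-[(3Z)-4-iodo-3-methylbut-3-en-1-yl]-1,3-dioxolane | I/C=C(/C)CCC1OCCO1 | intermediate
6 | (4Z)-5-iodo-4-methylpent-4-enal | I/C=C(/C)CCC=O | intermediate
7 | dimethyl (2S)-2-hydroxybutanedioate | COC(=O)C[C@H](O)C(=O)OC | starting material
8 | dilithium alkoxide-enolate of 7 | [Li+].[Li+].COC(=O)[C@@H]([O-])C=C([O-])OC | intermediate
9 | methyl (4S)-4-hydroxy-2-[(3Z)-4-iodo-3-methylbut-3-en-1-yl]-5-oxooxolane-3-carboxylate (mixture at ring C2 and C3) | COC(=O)C1C(CC/C(C)=C\I)OC(=O)[C@H]1O | intermediate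
10 | (2S,3E,7Z)-2-hydroxy-8-iodo-3-(methoxycarbonyl)-7-methylocta-3,7-dienoic acid | I/C=C(/C)CC/C=C(/C(=O)OC)[C@H](O)C(=O)O | intermediate
11 | (2S,3Z,7Z)-2-hydroxy-3-(hydroxymethyl)-8-iodo-7-methylocta-3,7-dienoic acid | I/C=C(/C)CC/C=C(/CO)[C@H](O)C(=O)O | intermediate
12 | (3S,4Z)-3-hydroxy-4-[(4Z)-5-iodo-4-methylpent-4-en-1-ylidene]oxolan-2-one | O=C1OC/C(=C/CC/C(C)=C\I)[C@@H]1O | intermediate
13 | (3S,4Z)-4-[(4Z)-5-iodo-4-methylpent-4-en-1-ylidene]oxolane-2,3-diol (anomer mixture) | OC1OC/C(=C/CC/C(C)=C\I)[C@@H]1O | intermediate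
14 | methyl acrylate | C=CC(=O)OC | starting material
15 | 2,2-dimethoxyacetaldehyde | COC(OC)C=O | starting material
16 | methyl 3-hydroxy-4,4-dimethoxy-2-methylidenebutanoate (racemic) | COC(=O)C(=C)C(O)C(OC)OC | intermediate
17 | methyl (2Z)-2-(bromomethyl)-4,4-dimethoxybut-2-enoate | COC(=O)/C(CBr)=C/C(OC)OC | intermediate
18 | allylindium reagent from 17 (drawn as the monovalent allylindium) | COC(=O)C(C[In])=CC(OC)OC | intermediate
19 | methyl (3R,4S,5S,6Z,10Z)-3-(dimethoxymethyl)-4,5-dihydroxy-6-(hydroxymethyl)-11-iodo-10-methyl-2-methylideneundeca-6,10-dienoate | C=C(C(=O)OC)[C@@H](C(OC)OC)[C@H](O)[C@@H](O)/C(CO)=C\CC/C(C)=C\I | intermediate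
20 | methyl (3R,4S)-4-[(4S,5Z)-2,2-di-tert-butyl-5-[(4Z)-5-iodo-4-methylpent-4-en-1-ylidene]-1,3,2-dioxasilinan-4-yl]-3-(dimethoxymethyl)-4-hydroxy-2-methylidenebutanoate | C=C(C(=O)OC)[C@@H](C(OC)OC)[C@H](O)[C@H]1O[Si](C(C)(C)C)(C(C)(C)C)OC/C1=C/CC/C(C)=C\I | intermediate
21 | (2S)-2-methylbutanoic anhydride | CC[C@H](C)C(=O)OC(=O)[C@@H](C)CC | starting material
22 | methyl (3R,4S)-4-[(4S,5Z)-2,2-di-tert-butyl-5-[(4Z)-5-iodo-4-methylpent-4-en-1-ylidene]-1,3,2-dioxasilinan-4-yl]-3-(dimethoxymethyl)-2-methylidene-4-[(2S)-2-methylbutanoyloxy]butanoate | C=C(C(=O)OC)[C@@H](C(OC)OC)[C@H](OC(=O)[C@@H](C)CC)[C@H]1O[Si](C(C)(C)C)(C(C)(C)C)OC/C1=C/CC/C(C)=C\I | intermediate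
23 | methyl (3R,4S)-4-[(4S,5Z)-2,2-di-tert-butyl-5-[(4Z)-5-iodo-4-methylpent-4-en-1-ylidene]-1,3,2-dioxasilinan-4-yl]-3-formyl-2-methylidene-4-[(2S)-2-methylbutanoyloxy]butanoate | C=C(C(=O)OC)[C@@H](C=O)[C@H](OC(=O)[C@@H](C)CC)[C@H]1O[Si](C(C)(C)C)(C(C)(C)C)OC/C1=C/CC/C(C)=C\I | intermediate
24 | alkenylchromium dichloride from 23 (CrCl2 in place of iodine at C5) | C=C(C(=O)OC)[C@@H](C=O)[C@H](OC(=O)[C@@H](C)CC)[C@H]1O[Si](C(C)(C)C)(C(C)(C)C)OC/C1=C/CC/C(C)=C\[Cr](Cl)Cl | intermediate
25 | ten-membered seco hydroxy ester of 26 (6R-hydroxyl free, C12 methyl ester; chromium alkoxide drawn as the alcohol) | C=C(C(=O)OC)[C@H]1[C@H](O)/C=C(/C)CC/C=C2/CO[Si](C(C)(C)C)(C(C)(C)C)O[C@@H]2[C@H]1OC(=O)[C@@H](C)CC | intermediate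
26 | (6R,7S,8S,9S)-9,14-O-(di-tert-butylsilanediyl)-9,14-dihydroxy-8-[(2S)-2-methylbutanoyloxy]germacra-1(10)Z,4Z,11(13)-trien-12,6-olide | C=C1C(=O)O[C@@H]2/C=C(/C)CC/C=C3/CO[Si](C(C)(C)C)(C(C)(C)C)O[C@@H]3[C@@H](OC(=O)[C@@H](C)CC)[C@@H]12 | intermediate
27 | (6R,7S,8S,9S)-9,14-dihydroxy-8-[(2S)-2-methylbutanoyloxy]germacra-1(10)Z,4Z,11(13)-trien-12,6-olide | C=C1C(=O)O[C@@H]2/C=C(/C)CC/C=C(/CO)[C@H](O)[C@@H](OC(=O)[C@@H](C)CC)[C@@H]12 | intermediate
28 | (6R,7S,8S,9S)-9-hydroxy-8-[(2S)-2-methylbutanoyloxy]-14-oxogermacra-1(10)E,4Z,11(13)-trien-12,6-olide | C=C1C(=O)O[C@@H]2/C=C(/C)CC/C=C(/C=O)[C@H](O)[C@@H](OC(=O)[C@@H](C)CC)[C@@H]12 | target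

**Step count and risks**

Total steps: 14. Longest linear sequence: 12 steps (1–5 and 8–14); steps 6–7 are a two-step side branch.

Steps most likely to fail:

1. Step 12. The alkenylchromium may add to the C6 aldehyde from both faces, with the wrong epimer locked at once as a cis-lactone, and intermolecular coupling may compete with the slow ten-membered closure. The fallback sets out from aldehyde 23 and separates ring closure from the setting of C6. The closure is run under the manganese-driven catalytic variant of the same reaction (CrCl2 cat., NiCl2 cat., Mn, Me3SiCl), which traps the C6 alkoxide as the seco trimethylsilyl ether F1 before it can lactonise. Mild methanolysis of that silyl ether (PPTS, MeOH, 0 °C) with immediate Dess–Martin oxidation should give the macrocyclic (Z)-enone F2. Corey–Bakshi–Shibata reduction, with the catalyst enantiomer that gives the 6R carbinol, returns the seco hydroxy ester 25, and PPTS-induced lactonisation brings the route back at 26.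

2. Step 8. Facial selectivity relative to C9 may be low, and the allylindium may be lost by 1,4-elimination of methoxide. The fallback sets out from bromide 17. Pd-catalysed borylation (B2pin2, Pd2(dba)3 cat.) should give the allylboronate F3 with the acetal carbon cis to the CH2B group. Its uncatalysed allylboration of lactol 13 runs through a closed six-membered transition state, which transfers the reagent geometry into the syn C7/C8 relationship, while the free C9 hydroxyl binds boron and directs the syn diol. Hydrolytic work-up comes back at triol 19.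

3. Step 3. Lactonisation and eliminative opening may be incomplete, or the lithium aldolate may revert by retro-aldol. The fallback sets out from aldehyde 6 and introduces the C9 oxygen later. A classical Stobbe condensation with dimethyl succinate (KOtBu, tBuOH) should give the half-ester F4, and iBu2AlH reduction with acidification should give the β-alkylidene lactone F5. Its potassium enolate (KN(SiMe3)2, −78 °C) is hydroxylated at the α-carbon with the enantiomer of (camphorsulfonyl)oxaziridine that gives the 3S alcohol (Davis oxidation), which comes back at hydroxy lactone 12.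

Further compounds
F1 | step 12 | seco trimethylsilyl ether of 25 (C6 epimer mixture) | C=C(C(=O)OC)[C@H]1C(O[Si](C)(C)C)/C=C(/C)CC/C=C2/CO[Si](C(C)(C)C)(C(C)(C)C)O[C@@H]2[C@H]1OC(=O)[C@@H](C)CC
F2 | step 12 | macrocyclic (Z)-enone (C6 ketone, C12 methyl ester) | C=C(C(=O)OC)[C@H]1C(=O)/C=C(/C)CC/C=C2/CO[Si](C(C)(C)C)(C(C)(C)C)O[C@@H]2[C@H]1OC(=O)[C@@H](C)CC
F3 | step 8 | methyl (2E)-4,4-dimethoxy-2-[(4,4,5,5-tetramethyl-1,3,2-dioxaborolan-2-yl)methyl]but-2-enoate | COC(=O)/C(CB1OC(C)(C)C(C)(C)O1)=C/C(OC)OC
F4 | step 3 | (3E,7Z)-8-iodo-3-(methoxycarbonyl)-7-methylocta-3,7-dienoic acid | I/C=C(/C)CC/C=C(/C(=O)OC)CC(=O)O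
F5 | step 3 | (4E)-4-[(4Z)-5-iodo-4-methylpent-4-en-1-ylidene]oxolan-2-one | O=C1OC/C(=C/CC/C(C)=C\I)C1
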